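**Plan** (labdane numbering throughout: ring A = C1–C5 and C10, ring B = C5–C10, chain C11–C15)
1. Retrosynthesis first cuts the C15 ester to the glycerol unit, then places a formyl group on C6 and cuts C5–C10 and C6–C7, opening ring A and ring B together to an acyclic (2E,8E)-trienal.
2. The feature that allows this: C8=C9 is the only ring olefin, so ring B is the cyclohexene left by a C7=C8–C9=C10 diene and a C5=C6 dienophile tied through C1–C4, and quaternary C4 leaves the enal without a γ-hydrogen.
3. The diene is traced back to methyl acetoacetate through C8 (ester to isopropenyl), C10–C20 (enol triflate methylation), C9–C11 and C1–C2 (two alkylations).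
4. Forward: the C2–C5 and C11–C15 iodides are made, the chain is assembled on acetoacetate, diene and enal are installed, one cycloaddition closes both rings, then C6 is decarbonylated, C15 oxidised, the acid esterified and the benzyl group removed.
5. Stereochemistry: C13 from (R)-citronellol; the C9=C10 geometry from a chelated (Z)-enol triflate and a retentive coupling; C5 and C10 from the chiral amine catalyst acting on that geometry; the glycerol centre from (R)-benzyl glycidyl ether.

Key step: step 15

Assumption: the diene is taken to add to the Re face of C5 in the benzyl-shielded iminium ion of the (2R,5R)-imidazolidinone, as the usual shielding model predicts; if the sense proved opposite, the (2S,5S)-catalyst would be used.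
Abbreviation: TBDPS = tert-butyldiphenylsilyl.

**Step 1**
Reactants: 1 2,2-dimethylpent-4-enal
Product: 2 5,5-dimethoxy-4,4-dimethylpent-1-ene
Conditions: HC(OMe)3, MeOH, p-TsOH·H2O (cat.), rt
Reagents that add atoms: trimethyl orthoformate COC(OC)OC; methanol CO
Why: Acid-catalysed acetalisation with the orthoformate as water scavenger should mask the non-enolisable C5 aldehyde for the carbanion steps that follow.

**Step 2**
Reactants: 2 5,5-dimethoxy-4,4-dimethylpent-1-ene
Product: 4 4,4-dimethoxy-3,3-dimethylbutan-1-ol, via ozonide 3 (not isolated)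
Conditions: O3 (to the indicator end point), CH2Cl2, −78 °C; then NaBH4, MeOH, −78 → 0 °C
Reagents that add atoms: ozone [O-][O+]=O
Why: Ozonolysis with reductive borohydride work-up should cut off the terminal carbon and leave C2 as a primary alcohol, the alkene reacting far faster with ozone than the acetal C–H and the acetal being stable to the basic reduction.

**Step 3**
Reactants: 4 4,4-dimethoxy-3,3-dimethylbutan-1-ol
Product: 5 4-iodo-1,1-dimethoxy-2,2-dimethylbutane
Conditions: I2, PPh3, imidazole, CH2Cl2, 0 °C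
Reagents that add atoms: iodine II
Why: Garegg–Samuelsson (Appel-type) iodination should convert the unhindered primary alcohol into the iodide by SN2 displacement, with imidazole buffering that spares the acetal.

**Step 4**
Reactants: 6 (R)-citronellol
Product: 7 TBDPS ether of (R)-citronellol
Conditions: TBDPSCl, imidazole, DMF, rt
Reagents that add atoms: tert-butylchlorodiphenylsilane CC(C)(C)[Si](Cl)(c1ccccc1)c1ccccc1
Why: Imidazole-promoted silylation of the primary alcohol should install a group that withstands the organolithium, Grignard and acidic iminium conditions ahead, with C13 untouched.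

**Step 5**
Reactants: 7 TBDPS ether of (R)-citronellol
Product: 9 (4R)-6-(TBDPS-oxy)-4-methylhexanoic acid, via aldehyde 8 (not isolated)
Conditions: RuCl3·xH2O (cat.), NaIO4, EtOAc/MeCN/H2O, rt
Reagents that add atoms: sodium periodate [Na+].[O-]I(=O)(=O)=O; water O
Why: RuO4 generated in situ (Sharpless oxidative cleavage) should cut the trisubstituted olefin to acetone and the aldehyde, which is oxidised on to the acid, without touching the silyl ether or the remote stereocentre.

**Step 6**
Reactants: 9 (4R)-6-(TBDPS-oxy)-4-methylhexanoic acid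
Product: 10 tert-butyl{[(3S)-5-iodo-3-methylpentyl]oxy}diphenylsilane
Conditions: PhI(OAc)2, I2, cyclohexane, hν (tungsten lamp), reflux
Reagents that add atoms: iodine II
Why: Suárez iododecarboxylation (a radical Hunsdiecker-type reaction) should give the primary iodide with loss of CO2, the primary radical being trapped by iodine faster than any hydrogen shift; the stereocentre is not involved and its descriptor changes only through CIP priorities.

**Step 7**
Reactants: 11 methyl acetoacetate; 5 4-iodo-1,1-dimethoxy-2,2-dimethylbutane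
Product: 13 methyl 8,8-dimethoxy-7,7-dimethyl-3-oxooctanoate, via acetoacetate dianion 12 (not isolated)
Conditions: NaH, THF, 0 °C; n-BuLi, 0 °C; then 5, 0 °C → rt
Reagents that add atoms: none
Why: Huckin–Weiler dianion alkylation: the terminal carbanion of the dianion is the more reactive site and should take the primary iodide at the γ-carbon only, forming C1–C2.

**Step 8**
Reactants: 13 methyl 8,8-dimethoxy-7,7-dimethyl-3-oxooctanoate; 10 tert-butyl{[(3S)-5-iodo-3-methylpentyl]oxy}diphenylsilane
Product: 14 methyl 2-[(3R)-5-(TBDPS-oxy)-3-methylpentyl]-8,8-dimethoxy-7,7-dimethyl-3-oxooctanoate (both C2 epimers)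
Conditions: Cs2CO3, DMF, 40 °C
Reagents that add atoms: none
Why: C-Alkylation of the doubly stabilised β-keto ester enolate with a primary iodide should form C9–C11; the new C9 centre is formed as both epimers and is erased in step 9.

**Step 9**
Reactants: 14 methyl 2-[(3R)-5-(TBDPS-oxy)-3-methylpentyl]-8,8-dimethoxy-7,7-dimethyl-3-oxooctanoate
Product: 16 methyl (2Z)-2-[(3R)-5-(TBDPS-oxy)-3-methylpentyl]-8,8-dimethoxy-7,7-dimethyl-3-(trifluoromethylsulfonyloxy)oct-2-enoate, via sodium enolate 15 (not isolated)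
Conditions: NaH, Et2O, 0 °C; then Tf2O, −78 → 0 °C
Reagents that add atoms: triflic anhydride O=S(=O)(OS(=O)(=O)C(F)(F)F)C(F)(F)F
Why: Deprotonation between the carbonyls gives the sodium-chelated enolate, and O-sulfonylation of this U-shaped chelate should place the triflate cis to the ester, i.e. the (Z)-enol triflate that fixes C1 cis to C11.

**Step 10**
Reactants: 16 (Z)-enol triflate
Product: 17 methyl (2E)-2-[(3R)-5-(TBDPS-oxy)-3-methylpentyl]-8,8-dimethoxy-3,7,7-trimethyloct-2-enoate
Conditions: MeMgBr, Fe(acac)3 (5 mol%), THF/NMP, −30 °C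
Reagents that add atoms: methylmagnesium bromide C[Mg]Br
Why: Iron-catalysed Kochi–Fürstner cross-coupling of the enol triflate with MeMgBr should install C20 cis to the ester with retention of olefin geometry, faster than Grignard attack on the hindered ester.

**Step 11**
Reactants: 17 tetrasubstituted (E)-enoate
Product: 19 (3E)-3-[(3R)-5-(TBDPS-oxy)-3-methylpentyl]-9,9-dimethoxy-2,4,8,8-tetramethylnon-3-en-2-ol, via methyl ketone 18 (not isolated)
Conditions: MeLi (4 equiv), Et2O, −78 → 0 °C
Reagents that add atoms: methyllithium [Li]C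
Why: Double 1,2-addition of methyllithium to the ester through ketone 18 should give the tertiary allylic alcohol that carries C7 and C17, the tetrasubstituted olefin being too hindered for conjugate addition.

**Step 12**
Reactants: 19 tertiary allylic alcohol
Product: 20 (3E)-3-[(3R)-5-(TBDPS-oxy)-3-methylpentyl]-9,9-dimethoxy-2,4,8,8-tetramethylnona-1,3-diene
Conditions: Burgess reagent, benzene, 50 °C
Reagents that add atoms: none
Why: Burgess dehydration (syn-elimination of the sulfamate ester) should give the isopropenyl group because only the two methyl groups offer β-hydrogens, and its non-acidic conditions should preserve the C9=C10 geometry and the acetal.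

**Step 13**
Reactants: 20 diene acetal
Product: 21 (6E)-7-[(3R)-5-(TBDPS-oxy)-3-methylpentyl]-2,2,6,8-tetramethylnona-6,8-dienal
Conditions: PPTS, acetone/H2O (10:1), 50 °C
Reagents that add atoms: water O
Why: Mild acid-catalysed hydrolysis of the dimethyl acetal should free the C5 aldehyde at an acidity too low to protonate the diene or cleave the TBDPS ether.

**Step 14**
Reactants: 21 diene aldehyde
Product: 22 (2E,8E)-9-[(3R)-5-(TBDPS-oxy)-3-methylpentyl]-4,4,8,10-tetramethylundeca-2,8,10-trienal
Conditions: Ph3P=CHCHO, toluene, 80 °C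
Reagents that add atoms: (triphenylphosphoranylidene)acetaldehyde O=CC=P(c1ccccc1)(c1ccccc1)c1ccccc1
Why: Wittig olefination with the stabilised formylmethylene ylide should give the (E)-enal on the non-enolisable neopentyl aldehyde, the temperature being held at 80 °C so that no uncatalysed cycloaddition of the product sets in.

**Step 15**
Reactants: 22 (2E,8E)-trienal
Product: 25 (1R,4aR,8aR)-4-[(3R)-5-(TBDPS-oxy)-3-methylpentyl]-3,4a,8,8-tetramethyl-1,2,4a,5,6,7,8,8a-octahydronaphthalene-1-carbaldehyde (C6-formyl trans-octalin with the C8=C9 olefin), via trienal iminium ion 23 (not isolated), via cycloadduct iminium ion 24 (not isolated)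
Conditions: (2R,5R)-5-benzyl-2-tert-butyl-3-methylimidazolidin-4-one·TfOH (20 mol%), MeCN/H2O (98:2), 0.05 M, −20 °C → rt
Reagents that add atoms: none
Why: Proposed new method: condensation of the enal with the imidazolidinone salt gives the (E)-iminium ion 23, whose lowered LUMO should let the tethered C7=C8–C9=C10 diene add across C5=C6 in a concerted but asynchronous [4+2] step (C5–C10 ahead of C6–C7), and hydrolysis of 24 returns the catalyst; the closest known reaction type is the imidazolidinone-catalysed type 1 intramolecular Diels–Alder reaction of trienals to trans-fused bicycles, which has not been shown for a diene terminus carrying two carbon groups or for an enal β-carbon next to a quaternary centre. Ring A closes as the six-membered tether ring through the C5–C10 bond alone, and ring B closes as the cycloadduct cyclohexene through C5–C10 and C6–C7, which leaves the olefin at C8=C9 and nowhere else. C5 and C6 take their absolute configuration from the benzyl-shielded iminium ion, which leaves the Re face of C5 open, and their trans relation from the (E)-enal. C10 is set relative to C5 by the endo transition state together with the C9=C10 geometry fixed in steps 9 and 10, the outer tether and the inner methyl placing C20 anti to H5, which is the trans fusion. The step needs endo over exo selectivity and one enantioface; the tether allows only one regiochemistry, and quaternary C4 blocks dienamine formation and favours the folded conformer.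

**Step 16**
Reactants: 25 C6-formyl trans-octalin
Product: 26 tert-butyl{[(3R)-3-methyl-5-[(4aR,8aR)-2,5,5,8a-tetramethyl-3,4,4a,5,6,7,8,8a-octahydronaphthalen-1-yl]pentyl]oxy}diphenylsilane
Conditions: RhCl(PPh3)3 (1.1 equiv), toluene, 110 °C
Reagents that add atoms: none
Why: Tsuji–Wilkinson decarbonylation (insertion of rhodium into the formyl C–H bond, CO extrusion and C–H reductive elimination) should replace the formyl group by hydrogen so that C6 becomes a methylene group, with C5 and C10 untouched.

**Step 17**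
Reactants: 26 decarbonylated silyl ether
Product: 27 (3R)-3-methyl-5-[(4aR,8aR)-2,5,5,8a-tetramethyl-3,4,4a,5,6,7,8,8a-octahydronaphthalen-1-yl]pentan-1-ol
Conditions: TBAF, THF, rt
Reagents that add atoms: none
Why: Fluoride-induced cleavage of the silyl ether should free the C15 alcohol without affecting the tetrasubstituted olefin.

**Step 18**
Reactants: 27 C15 alcohol
Product: 29 (3R)-3-methyl-5-[(4aR,8aR)-2,5,5,8a-tetramethyl-3,4,4a,5,6,7,8,8a-octahydronaphthalen-1-yl]pentanoic acid, via aldehyde 28 (not isolated)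
Conditions: TEMPO (20 mol%), PhI(OAc)2 (2.2 equiv), MeCN/H2O (1:1), rt
Reagents that add atoms: water O
Why: TEMPO/PhI(OAc)2 oxidation in aqueous acetonitrile (Epp–Widlanski conditions) should take the primary alcohol through aldehyde 28 and its hydrate to the acid, leaving the olefin and the non-epimerisable C13 centre alone.

**Step 19**
Reactants: 30 (R)-benzyl glycidyl ether
Product: 31 (2S)-3-(benzyloxy)-2-hydroxypropyl acetate
Conditions: AcOH (1.5 equiv), Et4NBr (5 mol%), toluene, 80 °C
Reagents that add atoms: acetic acid CC(=O)O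
Why: Ammonium halide-catalysed opening of the terminal epoxide by acetic acid should occur at the unhindered CH2 carbon, so the C–O bond of the stereocentre is not broken and the (2S)-alcohol arises from the (R)-epoxide by a change of CIP priorities only.

**Step 20**
Reactants: 29 labdenoic acid; 31 (2S)-3-(benzyloxy)-2-hydroxypropyl acetate
Product: 32 (2S)-1-(acetyloxy)-3-(benzyloxy)propan-2-yl (3R)-3-methyl-5-[(4aR,8aR)-2,5,5,8a-tetramethyl-3,4,4a,5,6,7,8,8a-octahydronaphthalen-1-yl]pentanoate
Conditions: DCC, DMAP (10 mol%), CH2Cl2, 0 °C → rt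
Reagents that add atoms: none
Why: Steglich esterification (carbodiimide activation with DMAP as acyl-transfer catalyst) should acylate the secondary alcohol on oxygen with retention at the glycerol centre, low temperature limiting acetyl migration.

**Step 21**
Reactants: 32 benzyl-protected ester
Product: 33 CNP0216082.1, (2S)-1-(acetyloxy)-3-hydroxypropan-2-yl (3R)-3-methyl-5-[(4aR,8aR)-2,5,5,8a-tetramethyl-3,4,4a,5,6,7,8,8a-octahydronaphthalen-1-yl]pentanoate
Conditions: H2 (1 atm), Pd/C, EtOAc, rt
Reagents that add atoms: none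
Why: Hydrogenolysis of the benzyl ether over Pd/C should free the primary alcohol, the hindered tetrasubstituted C8=C9 olefin resisting hydrogenation and the neutral aprotic medium suppressing acyl migration.

**Compound list**
1 | 2,2-dimethylpent-4-enal | C=CCC(C)(C)C=O | starting material
2 | 5,5-dimethoxy-4,4-dimethylpent-1-ene | C=CCC(C)(C)C(OC)OC | intermediate
3 | 3-(3,3-dimethoxy-2,2-dimethylpropyl)-1,2,4-trioxolane (ozonide of 2) | COC(OC)C(C)(C)CC1OCOO1 | intermediate
4 | 4,4-dimethoxy-3,3-dimethylbutan-1-ol | COC(OC)C(C)(C)CCO | intermediate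
5 | 4-iodo-1,1-dimethoxy-2,2-dimethylbutane | COC(OC)C(C)(C)CCI | intermediate
6 | (R)-citronellol, (3R)-3,7-dimethyloct-6-en-1-ol | OCC[C@H](C)CCC=C(C)C | starting material
7 | tert-butyl{[(3R)-3,7-dimethyloct-6-en-1-yl]oxy}diphenylsilane | CC(C)=CCC[C@@H](C)CCO[Si](c1ccccc1)(c1ccccc1)C(C)(C)C | intermediate
8 | (4R)-6-[(tert-butyldiphenylsilyl)oxy]-4-methylhexanal | O=CCC[C@@H](C)CCO[Si](c1ccccc1)(c1ccccc1)C(C)(C)C | intermediate
9 | (4R)-6-[(tert-butyldiphenylsilyl)oxy]-4-methylhexanoic acid | OC(=O)CC[C@@H](C)CCO[Si](c1ccccc1)(c1ccccc1)C(C)(C)C | intermediate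
10 | tert-butyl{[(3S)-5-iodo-3-methylpentyl]oxy}diphenylsilane | ICC[C@@H](C)CCO[Si](c1ccccc1)(c1ccccc1)C(C)(C)C | intermediate
11 | methyl acetoacetate | COC(=O)CC(C)=O | starting material
12 | sodium lithium dianion of methyl acetoacetate | COC([O-])=CC([O-])=C.[Na+].[Li+] | intermediate
13 | methyl 8,8-dimethoxy-7,7-dimethyl-3-oxooctanoate | COC(=O)CC(=O)CCCC(C)(C)C(OC)OC | intermediate
14 | methyl 2-{(3R)-5-[(tert-butyldiphenylsilyl)oxy]-3-methylpentyl}-8,8-dimethoxy-7,7-dimethyl-3-oxooctanoate (C2 epimers) | COC(=O)C(CC[C@@H](C)CCO[Si](c1ccccc1)(c1ccccc1)C(C)(C)C)C(=O)CCCC(C)(C)C(OC)OC | intermediate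
15 | sodium (Z)-enolate of 14 | COC(=O)/C(CC[C@@H](C)CCO[Si](c1ccccc1)(c1ccccc1)C(C)(C)C)=C(\[O-])CCCC(C)(C)C(OC)OC.[Na+] | intermediate
16 | methyl (2Z)-2-{(3R)-5-[(tert-butyldiphenylsilyl)oxy]-3-methylpentyl}-8,8-dimethoxy-7,7-dimethyl-3-{[(trifluoromethyl)sulfonyl]oxy}oct-2-enoate | COC(=O)/C(CC[C@@H](C)CCO[Si](c1ccccc1)(c1ccccc1)C(C)(C)C)=C(\OS(=O)(=O)C(F)(F)F)CCCC(C)(C)C(OC)OC | intermediate
17 | methyl (2E)-2-{(3R)-5-[(tert-butyldiphenylsilyl)oxy]-3-methylpentyl}-8,8-dimethoxy-3,7,7-trimethyloct-2-enoate | COC(=O)/C(CC[C@@H](C)CCO[Si](c1ccccc1)(c1ccccc1)C(C)(C)C)=C(\C)CCCC(C)(C)C(OC)OC | intermediate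
18 | (3E)-3-{(3R)-5-[(tert-butyldiphenylsilyl)oxy]-3-methylpentyl}-9,9-dimethoxy-4,8,8-trimethylnon-3-en-2-one | CC(=O)/C(CC[C@@H](C)CCO[Si](c1ccccc1)(c1ccccc1)C(C)(C)C)=C(\C)CCCC(C)(C)C(OC)OC | intermediate
19 | (3E)-3-{(3R)-5-[(tert-butyldiphenylsilyl)oxy]-3-methylpentyl}-9,9-dimethoxy-2,4,8,8-tetramethylnon-3-en-2-ol | CC(C)(O)/C(CC[C@@H](C)CCO[Si](c1ccccc1)(c1ccccc1)C(C)(C)C)=C(\C)CCCC(C)(C)C(OC)OC | intermediate
20 | (3E)-3-{(3R)-5-[(tert-butyldiphenylsilyl)oxy]-3-methylpentyl}-9,9-dimethoxy-2,4,8,8-tetramethylnona-1,3-diene | C=C(C)/C(CC[C@@H](C)CCO[Si](c1ccccc1)(c1ccccc1)C(C)(C)C)=C(\C)CCCC(C)(C)C(OC)OC | intermediate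
21 | (6E)-7-{(3R)-5-[(tert-butyldiphenylsilyl)oxy]-3-methylpentyl}-2,2,6,8-tetramethylnona-6,8-dienal | C=C(C)/C(CC[C@@H](C)CCO[Si](c1ccccc1)(c1ccccc1)C(C)(C)C)=C(\C)CCCC(C)(C)C=O | intermediate
22 | (2E,8E)-9-{(3R)-5-[(tert-butyldiphenylsilyl)oxy]-3-methylpentyl}-4,4,8,10-tetramethylundeca-2,8,10-trienal | C=C(C)/C(CC[C@@H](C)CCO[Si](c1ccccc1)(c1ccccc1)C(C)(C)C)=C(\C)CCCC(C)(C)/C=C/C=O | intermediate
23 | iminium triflate of trienal 22 with (2R,5R)-5-benzyl-2-tert-butyl-3-methylimidazolidin-4-one | C=C(C)/C(CC[C@@H](C)CCO[Si](c1ccccc1)(c1ccccc1)C(C)(C)C)=C(\C)CCCC(C)(C)/C=C/C=[N+]1[C@@H](C(C)(C)C)N(C)C(=O)[C@H]1Cc1ccccc1.[O-]S(=O)(=O)C(F)(F)F | intermediate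
24 | iminium triflate of cycloadduct 25 with the same imidazolidinone | CC(C)(C)[Si](c3ccccc3)(c4ccccc4)OCC[C@H](C)CCC1=C(C)C[C@@H](C=[N+]5[C@@H](C(C)(C)C)N(C)C(=O)[C@H]5Cc6ccccc6)[C@@H]2C(C)(C)CCC[C@@]12C.[O-]S(=O)(=O)C(F)(F)F | intermediate
25 | (1R,4aR,8aR)-4-{(3R)-5-[(tert-butyldiphenylsilyl)oxy]-3-methylpentyl}-3,4a,8,8-tetramethyl-1,2,4a,5,6,7,8,8a-octahydronaphthalene-1-carbaldehyde | CC(C)(C)[Si](c3ccccc3)(c4ccccc4)OCC[C@H](C)CCC1=C(C)C[C@@H](C=O)[C@@H]2C(C)(C)CCC[C@@]12C | intermediate
26 | tert-butyl{[(3R)-3-methyl-5-[(4aR,8aR)-2,5,5,8a-tetramethyl-3,4,4a,5,6,7,8,8a-octahydronaphthalen-1-yl]pentyl]oxy}diphenylsilane | CC(C)(C)[Si](c3ccccc3)(c4ccccc4)OCC[C@H](C)CCC1=C(C)CC[C@@H]2C(C)(C)CCC[C@@]12C | intermediate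
27 | (3R)-3-methyl-5-[(4aR,8aR)-2,5,5,8a-tetramethyl-3,4,4a,5,6,7,8,8a-octahydronaphthalen-1-yl]pentan-1-ol | OCC[C@H](C)CCC1=C(C)CC[C@@H]2C(C)(C)CCC[C@@]12C | intermediate
28 | (3R)-3-methyl-5-[(4aR,8aR)-2,5,5,8a-tetramethyl-3,4,4a,5,6,7,8,8a-octahydronaphthalen-1-yl]pentanal | O=CC[C@H](C)CCC1=C(C)CC[C@@H]2C(C)(C)CCC[C@@]12C | intermediate
29 | (3R)-3-methyl-5-[(4aR,8aR)-2,5,5,8a-tetramethyl-3,4,4a,5,6,7,8,8a-octahydronaphthalen-1-yl]pentanoic acid | OC(=O)C[C@H](C)CCC1=C(C)CC[C@@H]2C(C)(C)CCC[C@@]12C | intermediate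
30 | (R)-benzyl glycidyl ether, (2R)-2-[(benzyloxy)methyl]oxirane | C1[C@H](COCc2ccccc2)O1 | starting material
31 | (2S)-3-(benzyloxy)-2-hydroxypropyl acetate | CC(=O)OC[C@H](COCc1ccccc1)O | intermediate
32 | (2S)-1-(acetyloxy)-3-(benzyloxy)propan-2-yl (3R)-3-methyl-5-[(4aR,8aR)-2,5,5,8a-tetramethyl-3,4,4a,5,6,7,8,8a-octahydronaphthalen-1-yl]pentanoate | CC(=O)OC[C@H](COCc3ccccc3)OC(=O)C[C@H](C)CCC1=C(C)CC[C@@H]2C(C)(C)CCC[C@@]12C | intermediate
33 | CNP0216082.1, (2S)-1-(acetyloxy)-3-hydroxypropan-2-yl (3R)-3-methyl-5-[(4aR,8aR)-2,5,5,8a-tetramethyl-3,4,4a,5,6,7,8,8a-octahydronaphthalen-1-yl]pentanoate | CC(=O)OC[C@H](CO)OC(=O)C[C@H](C)CCC1=C(C)CC[C@@H]2C(C)(C)CCC[C@@]12C | target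

**Step count**
Total: 21 steps. Longest linear sequence: 17 steps (steps 1, 2, 3, 7–18, 20, 21, from 2,2-dimethylpent-4-enal).

**Steps most likely to fail**

Step 15 (the step proposed as a new method). The twisted, fully substituted diene may not reach the s-cis arrangement under the bulky iminium ion. The cycloaddition could then stall, stop after C5–C10 bond formation with proton loss, or lose endo and facial control. The fallback binds the dienophile to an auxiliary and activates it with a Lewis acid instead of an amine catalyst. Setting out from aldehyde 21, a Masamune–Roush Horner–Wadsworth–Emmons reaction (LiCl, i-Pr2NEt, MeCN) with diethyl {2-[(4R)-4-benzyl-2-oxo-1,3-oxazolidin-3-yl]-2-oxoethyl}phosphonate should give the (E)-trienimide F1. Me2AlCl (1.4 equiv, CH2Cl2, −30 °C) should then close the same two bonds through the chelated s-cis imide in an Evans-type intramolecular Diels–Alder reaction, the diene adding anti to the benzyl group, to give the cycloadduct imide F2. LiBH4 (THF, MeOH, 0 °C) should cleave the auxiliary to the primary alcohol F3, and Dess–Martin periodinane (CH2Cl2, NaHCO3) should return the route to aldehyde 25.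

Step 16. Insertion at the hindered formyl group may be slow, and the alkyl-rhodium intermediate may undergo β-hydride elimination, giving an olefin instead of the C6 methylene group. The fallback uses radical decarboxylation in place of metal-mediated decarbonylation. Setting out from aldehyde 25, Pinnick oxidation (NaClO2, NaH2PO4, 2-methyl-2-butene, t-BuOH/H2O) should give the carboxylic acid F4. Coupling with N-hydroxypyridine-2-thione (DCC, CH2Cl2, dark) should give the Barton ester F5, and photolysis with t-BuSH (benzene, hν, rt) should give silyl ether 26, where the route is rejoined.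

Step 12. Ionisation of the tertiary allylic sulfamate may lead to allylic transposition, proton loss towards C1 or C20, or loss of the C9=C10 geometry. The fallback uses carbonyl methylenation instead of alcohol dehydration. Setting out from ester 17, Me(MeO)NH·HCl with i-PrMgCl (THF, −20 °C) should give the Weinreb amide F6. MeMgBr (THF, 0 °C) should give methyl ketone 18, now isolated, and non-basic methylenation with Cp2TiMe2 (toluene, 65 °C) should give diene acetal 20, where the route is rejoined.

**Further compounds**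
F1 | step 15 | (4R)-4-benzyl-3-[(2E,8E)-9-{(3R)-5-[(tert-butyldiphenylsilyl)oxy]-3-methylpentyl}-4,4,8,10-tetramethylundeca-2,8,10-trienoyl]-1,3-oxazolidin-2-one | C=C(C)/C(CC[C@@H](C)CCO[Si](c1ccccc1)(c1ccccc1)C(C)(C)C)=C(\C)CCCC(C)(C)/C=C/C(=O)N1[C@H](Cc2ccccc2)COC1=O
F2 | step 15 | (4R)-4-benzyl-3-{[(1R,4aR,8aR)-4-{(3R)-5-[(tert-butyldiphenylsilyl)oxy]-3-methylpentyl}-3,4a,8,8-tetramethyl-1,2,4a,5,6,7,8,8a-octahydronaphthalen-1-yl]carbonyl}-1,3-oxazolidin-2-one | CC(C)(C)[Si](c3ccccc3)(c4ccccc4)OCC[C@H](C)CCC1=C(C)C[C@@H](C(=O)N5[C@H](Cc6ccccc6)COC5=O)[C@@H]2C(C)(C)CCC[C@@]12C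
F3 | step 15 | [(1R,4aR,8aR)-4-{(3R)-5-[(tert-butyldiphenylsilyl)oxy]-3-methylpentyl}-3,4a,8,8-tetramethyl-1,2,4a,5,6,7,8,8a-octahydronaphthalen-1-yl]methanol | CC(C)(C)[Si](c3ccccc3)(c4ccccc4)OCC[C@H](C)CCC1=C(C)C[C@@H](CO)[C@@H]2C(C)(C)CCC[C@@]12C
F4 | step 16 | (1R,4aR,8aR)-4-{(3R)-5-[(tert-butyldiphenylsilyl)oxy]-3-methylpentyl}-3,4a,8,8-tetramethyl-1,2,4a,5,6,7,8,8a-octahydronaphthalene-1-carboxylic acid | CC(C)(C)[Si](c3ccccc3)(c4ccccc4)OCC[C@H](C)CCC1=C(C)C[C@@H](C(=O)O)[C@@H]2C(C)(C)CCC[C@@]12C
F5 | step 16 | 2-thioxopyridin-1(2H)-yl ester of F4 (Barton ester) | CC(C)(C)[Si](c3ccccc3)(c4ccccc4)OCC[C@H](C)CCC1=C(C)C[C@@H](C(=O)On5ccccc5=S)[C@@H]2C(C)(C)CCC[C@@]12C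
F6 | step 12 | (2E)-2-{(3R)-5-[(tert-butyldiphenylsilyl)oxy]-3-methylpentyl}-N,8,8-trimethoxy-N,3,7,7-tetramethyloct-2-enamide | CON(C)C(=O)/C(CC[C@@H](C)CCO[Si](c1ccccc1)(c1ccccc1)C(C)(C)C)=C(\C)CCCC(C)(C)C(OC)OC
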